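## The problem

The target is a (3R)-isoflavan: a chroman (rings A and C) that carries ring B on C3. C3 is the only stereocentre and is flanked by two methylene groups (C2 and C4), so no other centre can control it; it must be set by a catalyst and then kept out of enolisable positions. Ring A is a resorcinol with four contiguous substituents: the C4 methylene at C4a, the ring oxygen at C8a, the 3-hydroxy-3-methylbutyl chain at C8 and a free hydroxyl at C7, with hydrogens only at C5 and C6. Ring B is a second resorcinol (oxygens at C2' and C4'), joined to C3 through C1' and bearing at C5' a 1,1-dimethylallyl group, a quaternary benzylic carbon with a vinyl substituent. That vinyl group forbids hydrogenation and hydrogenolysis once it is in place and, next to a free phenol, cyclises under strong acid. The tertiary alcohol of the C8 chain is also acid-sensitive (dehydration, closure onto O7), and the three phenols are oxidisable. Ring C has to be closed between O1 and C2 while the C2' oxygen of ring B is masked, because attack from that oxygen would give a dihydrobenzofuran. The feature that opens the way is the ring-A pattern itself: an oxygen-bearing carbon (C8a) between two alkyl-bearing carbons (C8 and C4a), a second oxygen at C7 and two adjacent CH positions is what a vinylketene and an oxygenated alkyne deliver in a benzannulation, so ring A can be built instead of substituted.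

## Retrosynthesis

**Final deprotection and ring C.** Target 32 is traced to its tris-silyl ether 31, so that the last step is a fluoride desilylation that spares the vinyl group and the tertiary alcohol. In 31 the O1–C2 bond is cut, giving triol 30, in which only the C8a phenol and a primary alcohol can react. This cut is preferred to a C4–C4a or C3–C4 cut at this stage because an intramolecular Mitsunobu etherification at a primary carbon does not touch C3. It also needs no discrimination among phenols as long as the ring-B oxygens stay silylated. Triol 30 comes from phenol 29 by acid methanolysis, which removes alkyl silyl ethers and leaves aryl silyl ethers.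

**Ring A (the strategic cut).** In 29 the bonds C8a–C8, C6–C7 and C4a–C8a are cut together. This removes the whole aromatic ring and leaves an acyclic (R)-diazo enone 18 and siloxyalkyne 24. Against electrophilic substitution of a 2-alkylresorcinol, this cut places every substituent of ring A by construction and delivers the C8a oxygen as the only free hydroxyl in the molecule, which is what ring C closure requires. The forward reaction must generate a vinylketene from 18 under conditions that the silyl ethers and the vinyl group survive, and must leave the homoallylic C3 centre alone.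

**Siloxyalkyne 24.** The O–C(sp) bond is cut back to terminal alkyne 21 (acetylide oxidation to the ynolate, then O-silylation). The tertiary carbinol is cut to methyl pent-4-ynoate 19 through alcohol 20. This is preferred to opening a 5,5-dimethyl lactone to an ester for ester homologation, because the tertiary hydroxy ester relactonises, whereas a double Grignard addition gives 20 directly with the triple bond already present.

**Diazo enone 18.** The diazo group is removed to methyl enone 16 (detrifluoroacetylative diazo transfer). The C=C bond of 16 is cut to aldehyde 15 and an acetonyl ylide. The aldehyde carbon of 15 is the future C4a, so the extra carbon of a four-carbon C3 building block ends up inside the aromatic ring.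

**Aldehyde 15.** The aldehyde is traced through Weinreb amide 14 and hydroxy amide 13 to (R)-lactone 12. A lactone is chosen because it holds C2 (as CH2O) and C4 (as CH2C=O) in different oxidation states from the outset. The amide route is preferred to a lactol Wittig reaction, whose hydroxy enone product can close to a tetrahydrofuran by oxa-Michael addition.

**The stereocentre.** The C3–C1' bond of 12 is cut to arylboronic acid 10 and furan-2(5H)-one 11. A rhodium/BINAP conjugate addition sets C3 at a carbon β to the carbonyl, so it is never enolisable in any later intermediate. The forward step must tolerate an ortho-silyloxy, electron-rich boronic acid.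

**Ring B.** Boronic acid 10 comes from bromide 7. The second silyl ether is removed to phenol 6. The 1,1-dimethylallyl group of 6 is traced by an aromatic Claisen rearrangement to prenyl ether 4, in which bromine blocks the para position and the silyloxy group crowds the other ortho position. Ether 4 comes from 3 and then from 4-bromobenzene-1,3-diol 1 and prenyl bromide 2. The bromine therefore serves twice: as a blocking group in the rearrangement and as the handle for boron.

## Roads not taken

Alternative 1: The cut is C3–C4 together with O1–C2. A ring-A sulfone, 5-hydroxy-6-[(phenylsulfonyl)methyl]-3,4-dihydrochromen-2-one A1 (the C8 chain tied back to O7 as a lactone), would lose sulfinate under mild base to unmask an ortho-quinone methide. The enamine formed from ring-B arylacetaldehyde A2 and a diarylprolinol silyl ether would add at C4, and the phenol would close onto the aldehyde to give lactol A3.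
- Merits: it is convergent, both rings come from aromatic feedstocks, and the C3–C4 bond, the stereocentre and ring C form in one organocatalytic operation without photochemistry. The step count is probably lower than that of the chosen plan.
- Weak points: C3 in A3 is benzylic and α to a masked aldehyde, so its configuration is at risk through the ring-opened form until C2 is reduced. C2 must then be taken from lactol to methylene, either by ionic hydrogenation under Lewis acid (at odds with the vinyl group and the silyl ethers) or by reduction to a diol and the same Mitsunobu closure used here. The lactone must also accept two methyl nucleophiles. A2 is an electron-rich, self-condensing arylacetaldehyde. A1 requires a sulfonylmethyl group ortho rather than para to the free phenol.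
- Comparison: this road is shorter. The chosen plan sets against it a stereocentre that is never α to a carbonyl and a ring A whose substitution pattern is fixed by mechanism.

Alternative 2: The cut is C3–C4 through a temporary ether between O2' and C4. Aryldiazoacetate A4 would undergo intramolecular benzylic C–H insertion under Rh2(S-PTTL)4 to give cis-dihydrobenzofuran A5 with the target's C3 configuration.
- Merits: the insertion is intramolecular and belongs to a well-studied enantioselective reaction class.
- Weak points: the temporary benzylic C–O bond must afterwards be cleaved reductively. Hydrogenolysis would saturate the vinyl group, and dissolving-metal or silane/acid conditions threaten the silyl ethers and the tertiary alcohol. C3 is benzylic and α to an ester both in A5 and after ring opening, so it can epimerise before the ester is reduced to C2. The carbenoid may also cyclopropanate the vinyl group of a second molecule. Ring A still has to be assembled by aromatic substitution, and the second stereocentre that is created is discarded.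
- Comparison: the step count is no better than in the chosen plan, and the reductive C–O scission conflicts directly with ring B. The chosen plan has no such step.

Alternative 3: The cut is C3–C1' together with C4–C4a, with no ring formed. Vinylboron ate complex A6 (ring B on boron, as its bis-methoxymethyl ether) would react with ring-A aryl bromide A7 under Pd(OAc)2 and MandyPhos. A palladium-induced 1,2-shift would place ring B on C3, and reductive elimination would attach ring A to C4, giving secondary boronate A8.
- Merits: this is the most convergent and probably the shortest road. A7 is available by monobromination of a symmetrical 2-alkylresorcinol diether, so ring A poses no regiochemical problem there.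
- Weak points: boron sits on C3 where C2 is needed, so a one-carbon homologation and oxidation must follow before the same Mitsunobu closure. Both coupling partners carry ortho oxygen substituents in the enantio-determining step, and a bromide electrophile needs halide scavenging. The methoxymethyl ethers that stabilise the aryllithium call for acid at the end, which endangers the tertiary alcohol and the 1,1-dimethylallyl phenol.
- Comparison: in step economy this road is better. The chosen plan offers instead an enantioselective step of a long-established type on a simple acceptor and an endgame that uses only fluoride, and it makes the crowded ring A without relying on any aromatic substitution.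

Key step: step 15

Assumption: mono-O-alkylation of 1 is taken to occur mainly at the hydroxyl para to bromine (the less hindered oxygen, whose phenoxide is the more nucleophilic); the regioisomer and the bis-ether are removed by chromatography.
Assumption: the sense of induction in step 6 is assigned by analogy with cycloalkenones, where (S)-BINAP delivers the aryl group to the face that corresponds to the (4S)-lactone; (R)-BINAP is therefore specified.
Abbreviations: TBS = tert-butyl(dimethyl)silyl; TES = triethylsilyl; TIPS = tri(propan-2-yl)silyl; ArB = 2,4-bis[tert-butyl(dimethyl)silyloxy]-5-(2-methylbut-3-en-2-yl)phenyl (ring B, attached through C1'; TBS ethers on O2' and O4').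

## Route

Step 1
Reactants: 1 4-bromobenzene-1,3-diol; 2 1-bromo-3-methylbut-2-ene
Product: 3 2-bromo-5-[(3-methylbut-2-en-1-yl)oxy]phenol
Conditions: K2CO3 (1.1 equiv), acetone, rt, slow addition of 2 (1.0 equiv)
Reagents that add atoms: none
Why: Williamson etherification; the hydroxyl para to bromine is unhindered and its phenoxide the more nucleophilic, so the mono-ether at that oxygen should predominate and is separated from regioisomer and bis-ether.

Step 2
Reactants: 3 2-bromo-5-[(3-methylbut-2-en-1-yl)oxy]phenol
Product: 4 [2-bromo-5-[(3-methylbut-2-en-1-yl)oxy]phenoxy](tert-butyl)dimethylsilane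
Conditions: TBSCl, imidazole, DMF, rt
Reagents that add atoms: tert-butyl(chloro)dimethylsilane, CC(C)(C)[Si](C)(C)Cl
Why: Standard silylation of a phenol; the bulky silyloxy group, buttressed by the adjacent bromine, shields the ring carbon between the two oxygens in the next step.

Step 3
Reactants: 4 [2-bromo-5-[(3-methylbut-2-en-1-yl)oxy]phenoxy](tert-butyl)dimethylsilane
Product: 6 4-bromo-5-[tert-butyl(dimethyl)silyloxy]-2-(2-methylbut-3-en-2-yl)phenol, via ortho-dienone 5 (not isolated)
Conditions: PhNEt2, 180 °C, sealed tube, short reaction time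
Reagents that add atoms: none
Why: Aromatic Claisen rearrangement; the [3,3] shift inverts the prenyl unit and delivers the 1,1-dimethylallyl group to the open ortho carbon, the para position being blocked by bromine and the other ortho carbon crowded by the silyloxy group; dienone 5 tautomerises to phenol 6.

Step 4
Reactants: 6 4-bromo-5-[tert-butyl(dimethyl)silyloxy]-2-(2-methylbut-3-en-2-yl)phenol
Product: 7 1-bromo-2,4-bis[tert-butyl(dimethyl)silyloxy]-5-(2-methylbut-3-en-2-yl)benzene
Conditions: TBSCl, imidazole, DMF, 40 °C
Reagents that add atoms: tert-butyl(chloro)dimethylsilane, CC(C)(C)[Si](C)(C)Cl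
Why: Silylation of a phenol hindered on one side only; gentle warming in DMF should suffice, and the product carries the same silyl group on both ring-B oxygens.

Step 5
Reactants: 7 1-bromo-2,4-bis[tert-butyl(dimethyl)silyloxy]-5-(2-methylbut-3-en-2-yl)benzene
Product: 10 {2,4-bis[tert-butyl(dimethyl)silyloxy]-5-(2-methylbut-3-en-2-yl)phenyl}boronic acid, via aryllithium 8 (not isolated), via lithium triisopropoxyborate 9 (not isolated)
Conditions: B(Oi-Pr)3, n-BuLi, THF/toluene, −78 °C (n-BuLi added to the mixture); then 1 M HCl to pH 5
Reagents that add atoms: triisopropyl borate, CC(C)OB(OC(C)C)OC(C)C; water, O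
Why: Lithium–bromine exchange with in situ borate trapping; capture of aryllithium 8 by the borate at −78 °C should outrun oxygen-to-carbon silyl migration, and mild hydrolysis of 9 gives the boronic acid.

Step 6
Reactants: 10 {2,4-bis[tert-butyl(dimethyl)silyloxy]-5-(2-methylbut-3-en-2-yl)phenyl}boronic acid; 11 furan-2(5H)-one
Product: 12 (4R)-4-ArB-oxolan-2-one
Conditions: [Rh(OH)((R)-BINAP)]2 (cat.), 11 (3 equiv), 1,4-dioxane/H2O 10:1, 35 °C
Reagents that add atoms: none
Why: Hayashi–Miyaura conjugate addition; the aryl–rhodium species inserts the lactone C=C on the face selected by (R)-BINAP, setting the future C3 as R, and the hydroxo complex allows a low temperature that limits protodeboronation of the electron-rich boronic acid.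

Step 7
Reactants: 12 (4R)-4-ArB-oxolan-2-one
Product: 13 (3R)-3-ArB-4-hydroxy-N-methoxy-N-methylbutanamide
Conditions: MeNH(OMe)·HCl, AlMe3, CH2Cl2, 0 °C to rt; aq. potassium sodium tartrate
Reagents that add atoms: N,O-dimethylhydroxylamine hydrochloride, CNOC.Cl
Why: Weinreb aminolysis of a lactone by the aluminium amide; the stereocentre is β to the carbonyl and not enolisable, and the product is silylated at once to prevent relactonisation.

Step 8
Reactants: 13 (3R)-3-ArB-4-hydroxy-N-methoxy-N-methylbutanamide
Product: 14 (3R)-3-ArB-4-[tert-butyl(dimethyl)silyloxy]-N-methoxy-N-methylbutanamide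
Conditions: TBSCl, imidazole, DMF, 0 °C to rt
Reagents that add atoms: tert-butyl(chloro)dimethylsilane, CC(C)(C)[Si](C)(C)Cl
Why: Silylation of a primary alcohol; the resulting alkyl silyl ether is the one silyl group on this fragment that mild acid will later remove selectively.

Step 9
Reactants: 14 (3R)-3-ArB-4-[tert-butyl(dimethyl)silyloxy]-N-methoxy-N-methylbutanamide
Product: 15 (3R)-3-ArB-4-[tert-butyl(dimethyl)silyloxy]butanal
Conditions: i-Bu2AlH, THF, −78 °C; aq. potassium sodium tartrate
Reagents that add atoms: none
Why: Reduction of a Weinreb amide stops at the aldehyde through the chelated tetrahedral intermediate; the aldehyde has no stereocentre at its α-carbon.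

Step 10
Reactants: 15 (3R)-3-ArB-4-[tert-butyl(dimethyl)silyloxy]butanal
Product: 16 (3E,6R)-6-ArB-7-[tert-butyl(dimethyl)silyloxy]hept-3-en-2-one
Conditions: Ph3P=CHC(O)CH3, toluene, 80 °C
Reagents that add atoms: 1-(triphenyl-λ5-phosphanylidene)propan-2-one, CC(=O)C=P(c1ccccc1)(c1ccccc1)c1ccccc1
Why: Wittig olefination with a stabilised ylide gives the (E)-enone under neutral conditions that leave the aryl silyl ethers untouched.

Step 11
Reactants: 16 (3E,6R)-6-ArB-7-[tert-butyl(dimethyl)silyloxy]hept-3-en-2-one
Product: 18 (3E,6R)-6-ArB-7-[tert-butyl(dimethyl)silyloxy]-1-diazohept-3-en-2-one, via trifluoroacetyl diketone 17 (not isolated)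
Conditions: LiHMDS, THF, −78 °C; CF3CO2CH2CF3; aq. HCl; then MsN3, Et3N, H2O (1 equiv), MeCN, rt
Reagents that add atoms: methanesulfonyl azide, CS(=O)(=O)N=[N+]=[N-] (2,2,2-trifluoroethyl trifluoroacetate, O=C(OCC(F)(F)F)C(F)(F)F, supplies the trifluoroacetyl group of 17 only)
Why: Detrifluoroacetylative diazo transfer; kinetic deprotonation at the methyl group, Claisen trifluoroacetylation and diazo transfer to the activated methylene with loss of the trifluoroacetyl group give the α'-diazo enone with the (E)-alkene intact.

Step 12
Reactants: 19 methyl pent-4-ynoate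
Product: 20 2-methylhex-5-yn-2-ol
Conditions: MeMgBr (3.5 equiv), THF, 0 °C to rt; then cold 1 M HCl
Reagents that add atoms: methylmagnesium bromide, C[Mg]Br
Why: Double Grignard addition to an ester gives the tertiary carbinol; the excess reagent covers deprotonation of the alkyne C–H, which is restored on work-up.

Step 13
Reactants: 20 2-methylhex-5-yn-2-ol
Product: 21 triethyl[(2-methylhex-5-yn-2-yl)oxy]silane
Conditions: TESOTf, 2,6-lutidine, CH2Cl2, −78 to 0 °C
Reagents that add atoms: triethylsilyl trifluoromethanesulfonate, CC[Si](CC)(CC)OS(=O)(=O)C(F)(F)F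
Why: A silyl triflate silylates the tertiary alcohol cleanly; the triethylsilyl ether survives organolithium chemistry and the benzannulation and is later removed by the same mild acid as the primary TBS ether.

Step 14
Reactants: 21 triethyl[(2-methylhex-5-yn-2-yl)oxy]silane
Product: 24 triethyl({2-methyl-6-[tri(propan-2-yl)silyloxy]hex-5-yn-2-yl}oxy)silane, via lithium acetylide 22 (not isolated), via lithium ynolate 23 (not isolated)
Conditions: n-BuLi, THF, −78 °C; LiOOt-Bu (from t-BuOOH and LiHMDS), −78 to 0 °C; TIPSOTf, −78 to 0 °C
Reagents that add atoms: tert-butyl hydroperoxide, CC(C)(C)OO; tri(propan-2-yl)silyl trifluoromethanesulfonate, CC(C)[Si](OS(=O)(=O)C(F)(F)F)(C(C)C)C(C)C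
Why: Oxidation of the lithium acetylide with lithium tert-butyl peroxide gives the ynolate, and the bulky silyl triflate traps it on oxygen, the established route to triisopropylsiloxyalkynes.

Step 15
Reactants: 18 (3E,6R)-6-ArB-7-[tert-butyl(dimethyl)silyloxy]-1-diazohept-3-en-2-one; 24 triethyl({2-methyl-6-[tri(propan-2-yl)silyloxy]hex-5-yn-2-yl}oxy)silane
Product: 29 6-[(2R)-2-ArB-3-[tert-butyl(dimethyl)silyloxy]propyl]-2-[3-methyl-3-(triethylsilyloxy)butyl]-3-[tri(propan-2-yl)silyloxy]phenol, via vinylketene 25 (not isolated), via vinylcyclobutenone 26 (not isolated), via dienylketene 27 (not isolated), via cyclohexadienone 28 (not isolated)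
Conditions: hν (medium-pressure Hg lamp, Pyrex filter, above 300 nm), 24 (1.3 equiv), degassed ClCH2CH2Cl, rt; then 80 °C
Reagents that add atoms: none
Why: Irradiation of 18 expels N2 with a 1,2-shift of the alkenyl group (photochemical Wolff rearrangement, which creates C5–C6) to give vinylketene 25, whose ketene carbon is attacked by the non-oxygenated carbon of siloxyalkyne 24 in a regiospecific [2+2] cycloaddition (C8a–C8 and C6–C7) to give vinylcyclobutenone 26. Heating reversibly opens 26 by 4π electrocyclic cleavage to dienylketene 27, which closes the six-membered carbocycle of ring A by 6π electrocyclisation (C4a–C8a) to cyclohexadienone 28, and this tautomerises to phenol 29. The closest known reaction type is the benzannulation of α-diazo enones with trialkylsiloxyalkynes to give resorcinol monosilyl ethers. No stereocentre is formed, and C3 is homoallylic to the reacting system, bears no acidic hydrogen and should pass through unchanged. The step needs regioselectivity (oxygen at C7, chain at C8), which the polarity of the ketene–ynol ether addition secures. It also needs the ketene to choose 24 over the isolated vinyl group and over product phenol, which the high nucleophilicity and slight excess of 24 and the accumulation of 26 before the thermal stage should secure. The (E)-alkene of 18 places the side arm outward in the 6π closure, and light above 300 nm is chosen so that the diazo ketone and not the silylated resorcinol ring absorbs.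

Step 16
Reactants: 29 6-[(2R)-2-ArB-3-[tert-butyl(dimethyl)silyloxy]propyl]-2-[3-methyl-3-(triethylsilyloxy)butyl]-3-[tri(propan-2-yl)silyloxy]phenol
Product: 30 6-[(2R)-2-ArB-3-hydroxypropyl]-2-(3-hydroxy-3-methylbutyl)-3-[tri(propan-2-yl)silyloxy]phenol
Conditions: camphorsulfonic acid (0.2 equiv), MeOH/CH2Cl2 1:1, 0 °C to rt
Reagents that add atoms: none
Why: Acid-catalysed methanolysis cleaves the two alkyl silyl ethers (primary TBS, tertiary TES), while the three aryl silyl ethers, which are stable to acid and labile only to base or fluoride, should remain.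

Step 17
Reactants: 30 6-[(2R)-2-ArB-3-hydroxypropyl]-2-(3-hydroxy-3-methylbutyl)-3-[tri(propan-2-yl)silyloxy]phenol
Product: 31 4-[(3R)-3-ArB-7-[tri(propan-2-yl)silyloxy]-3,4-dihydro-2H-chromen-8-yl]-2-methylbutan-2-ol
Conditions: PPh3, DIAD, THF (0.01 M), 0 °C to rt
Reagents that add atoms: none
Why: Intramolecular Mitsunobu etherification (6-exo-tet) of the only free phenol with the primary alcohol closes ring C; the tertiary alcohol is inert, the ring-B oxygens are silylated so no dihydrobenzofuran can form, and C3 is not a reacting centre.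

Step 18
Reactants: 31 4-[(3R)-3-ArB-7-[tri(propan-2-yl)silyloxy]-3,4-dihydro-2H-chromen-8-yl]-2-methylbutan-2-ol
Product: 32 (3R)-3-[2,4-dihydroxy-5-(2-methylbut-3-en-2-yl)phenyl]-8-(3-hydroxy-3-methylbutyl)-3,4-dihydro-2H-chromen-7-ol
Conditions: TBAF, AcOH, THF, 0 °C to rt, under argon
Reagents that add atoms: none
Why: Fluoride cleaves the three aryl silyl ethers; acetic acid buffering keeps the electron-rich phenols protonated, and neither the vinyl group nor the tertiary alcohol is affected.

## Compound list

1 | 4-bromobenzene-1,3-diol | Oc1ccc(Br)c(O)c1 | starting material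
2 | 1-bromo-3-methylbut-2-ene | CC(C)=CCBr | starting material
3 | 2-bromo-5-[(3-methylbut-2-en-1-yl)oxy]phenol | CC(C)=CCOc1ccc(Br)c(O)c1 | intermediate
4 | [2-bromo-5-[(3-methylbut-2-en-1-yl)oxy]phenoxy](tert-butyl)dimethylsilane | CC(C)=CCOc1ccc(Br)c(O[Si](C)(C)C(C)(C)C)c1 | intermediate
5 | 4-bromo-3-[tert-butyl(dimethyl)silyloxy]-6-(2-methylbut-3-en-2-yl)cyclohexa-2,4-dien-1-one (ortho-dienone, not isolated) | O=C1C=C(O[Si](C)(C)C(C)(C)C)C(Br)=CC1C(C)(C)C=C | intermediate
6 | 4-bromo-5-[tert-butyl(dimethyl)silyloxy]-2-(2-methylbut-3-en-2-yl)phenol | Oc1cc(O[Si](C)(C)C(C)(C)C)c(Br)cc1C(C)(C)C=C | intermediate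
7 | 1-bromo-2,4-bis[tert-butyl(dimethyl)silyloxy]-5-(2-methylbut-3-en-2-yl)benzene | C=CC(C)(C)c1cc(Br)c(O[Si](C)(C)C(C)(C)C)cc1O[Si](C)(C)C(C)(C)C | intermediate
8 | ArB-lithium (aryllithium, not isolated) | [Li]c1cc(C(C)(C)C=C)c(O[Si](C)(C)C(C)(C)C)cc1O[Si](C)(C)C(C)(C)C | intermediate
9 | lithium ArB-tri(propan-2-yloxy)borate (not isolated) | [Li+].CC(C)O[B-](OC(C)C)(OC(C)C)c1cc(C(C)(C)C=C)c(O[Si](C)(C)C(C)(C)C)cc1O[Si](C)(C)C(C)(C)C | intermediate
10 | {2,4-bis[tert-butyl(dimethyl)silyloxy]-5-(2-methylbut-3-en-2-yl)phenyl}boronic acid | OB(O)c1cc(C(C)(C)C=C)c(O[Si](C)(C)C(C)(C)C)cc1O[Si](C)(C)C(C)(C)C | intermediate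
11 | furan-2(5H)-one | O=C1OCC=C1 | starting material
12 | (4R)-4-ArB-oxolan-2-one | O=C1C[C@H](c2cc(C(C)(C)C=C)c(O[Si](C)(C)C(C)(C)C)cc2O[Si](C)(C)C(C)(C)C)CO1 | intermediate
13 | (3R)-3-ArB-4-hydroxy-N-methoxy-N-methylbutanamide | CON(C)C(=O)C[C@@H](CO)c1cc(C(C)(C)C=C)c(O[Si](C)(C)C(C)(C)C)cc1O[Si](C)(C)C(C)(C)C | intermediate
14 | (3R)-3-ArB-4-[tert-butyl(dimethyl)silyloxy]-N-methoxy-N-methylbutanamide | CON(C)C(=O)C[C@@H](CO[Si](C)(C)C(C)(C)C)c1cc(C(C)(C)C=C)c(O[Si](C)(C)C(C)(C)C)cc1O[Si](C)(C)C(C)(C)C | intermediate
15 | (3R)-3-ArB-4-[tert-butyl(dimethyl)silyloxy]butanal | O=CC[C@@H](CO[Si](C)(C)C(C)(C)C)c1cc(C(C)(C)C=C)c(O[Si](C)(C)C(C)(C)C)cc1O[Si](C)(C)C(C)(C)C | intermediate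
16 | (3E,6R)-6-ArB-7-[tert-butyl(dimethyl)silyloxy]hept-3-en-2-one | CC(=O)/C=C/C[C@@H](CO[Si](C)(C)C(C)(C)C)c1cc(C(C)(C)C=C)c(O[Si](C)(C)C(C)(C)C)cc1O[Si](C)(C)C(C)(C)C | intermediate
17 | (5E,8R)-8-ArB-9-[tert-butyl(dimethyl)silyloxy]-1,1,1-trifluoronon-5-ene-2,4-dione (not isolated) | O=C(CC(=O)/C=C/C[C@@H](CO[Si](C)(C)C(C)(C)C)c1cc(C(C)(C)C=C)c(O[Si](C)(C)C(C)(C)C)cc1O[Si](C)(C)C(C)(C)C)C(F)(F)F | intermediate
18 | (3E,6R)-6-ArB-7-[tert-butyl(dimethyl)silyloxy]-1-diazohept-3-en-2-one | [N-]=[N+]=CC(=O)/C=C/C[C@@H](CO[Si](C)(C)C(C)(C)C)c1cc(C(C)(C)C=C)c(O[Si](C)(C)C(C)(C)C)cc1O[Si](C)(C)C(C)(C)C | intermediate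
19 | methyl pent-4-ynoate | C#CCCC(=O)OC | starting material
20 | 2-methylhex-5-yn-2-ol | C#CCCC(C)(C)O | intermediate
21 | triethyl[(2-methylhex-5-yn-2-yl)oxy]silane | C#CCCC(C)(C)O[Si](CC)(CC)CC | intermediate
22 | lithium acetylide of 21 (not isolated) | [Li]C#CCCC(C)(C)O[Si](CC)(CC)CC | intermediate
23 | lithium ynolate, lithium 5-methyl-5-(triethylsilyloxy)hex-1-yn-1-olate (not isolated) | [Li]OC#CCCC(C)(C)O[Si](CC)(CC)CC | intermediate
24 | triethyl({2-methyl-6-[tri(propan-2-yl)silyloxy]hex-5-yn-2-yl}oxy)silane | CC(C)[Si](C(C)C)(C(C)C)OC#CCCC(C)(C)O[Si](CC)(CC)CC | intermediate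
25 | (3E,6R)-6-ArB-7-[tert-butyl(dimethyl)silyloxy]hepta-1,3-dien-1-one (vinylketene, not isolated) | O=C=C/C=C/C[C@@H](CO[Si](C)(C)C(C)(C)C)c1cc(C(C)(C)C=C)c(O[Si](C)(C)C(C)(C)C)cc1O[Si](C)(C)C(C)(C)C | intermediate
26 | 4-[(1E,4R)-4-ArB-5-[tert-butyl(dimethyl)silyloxy]pent-1-en-1-yl]-2-[3-methyl-3-(triethylsilyloxy)butyl]-3-[tri(propan-2-yl)silyloxy]cyclobut-2-en-1-one (both configurations at the ring sp3 carbon, not isolated) | O=C1C(CCC(C)(C)O[Si](CC)(CC)CC)=C(O[Si](C(C)C)(C(C)C)C(C)C)C1/C=C/C[C@@H](CO[Si](C)(C)C(C)(C)C)c1cc(C(C)(C)C=C)c(O[Si](C)(C)C(C)(C)C)cc1O[Si](C)(C)C(C)(C)C | intermediate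
27 | (3E,5E,8R)-8-ArB-9-[tert-butyl(dimethyl)silyloxy]-2-[3-methyl-3-(triethylsilyloxy)butyl]-3-[tri(propan-2-yl)silyloxy]nona-1,3,5-trien-1-one (dienylketene, not isolated) | O=C=C(CCC(C)(C)O[Si](CC)(CC)CC)/C(O[Si](C(C)C)(C(C)C)C(C)C)=C\C=C\C[C@@H](CO[Si](C)(C)C(C)(C)C)c1cc(C(C)(C)C=C)c(O[Si](C)(C)C(C)(C)C)cc1O[Si](C)(C)C(C)(C)C | intermediate
28 | 6-[(2R)-2-ArB-3-[tert-butyl(dimethyl)silyloxy]propyl]-2-[3-methyl-3-(triethylsilyloxy)butyl]-3-[tri(propan-2-yl)silyloxy]cyclohexa-2,4-dien-1-one (not isolated) | O=C1C(CCC(C)(C)O[Si](CC)(CC)CC)=C(O[Si](C(C)C)(C(C)C)C(C)C)C=CC1C[C@@H](CO[Si](C)(C)C(C)(C)C)c1cc(C(C)(C)C=C)c(O[Si](C)(C)C(C)(C)C)cc1O[Si](C)(C)C(C)(C)C | intermediate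
29 | 6-[(2R)-2-ArB-3-[tert-butyl(dimethyl)silyloxy]propyl]-2-[3-methyl-3-(triethylsilyloxy)butyl]-3-[tri(propan-2-yl)silyloxy]phenol | CC(C)[Si](C(C)C)(C(C)C)Oc1ccc(C[C@@H](CO[Si](C)(C)C(C)(C)C)c2cc(C(C)(C)C=C)c(O[Si](C)(C)C(C)(C)C)cc2O[Si](C)(C)C(C)(C)C)c(O)c1CCC(C)(C)O[Si](CC)(CC)CC | intermediate
30 | 6-[(2R)-2-ArB-3-hydroxypropyl]-2-(3-hydroxy-3-methylbutyl)-3-[tri(propan-2-yl)silyloxy]phenol | CC(C)[Si](C(C)C)(C(C)C)Oc1ccc(C[C@@H](CO)c2cc(C(C)(C)C=C)c(O[Si](C)(C)C(C)(C)C)cc2O[Si](C)(C)C(C)(C)C)c(O)c1CCC(C)(C)O | intermediate
31 | 4-[(3R)-3-ArB-7-[tri(propan-2-yl)silyloxy]-3,4-dihydro-2H-chromen-8-yl]-2-methylbutan-2-ol | C=CC(C)(C)c1cc([C@@H]2COc3c(ccc(O[Si](C(C)C)(C(C)C)C(C)C)c3CCC(C)(C)O)C2)c(O[Si](C)(C)C(C)(C)C)cc1O[Si](C)(C)C(C)(C)C | intermediate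
32 | (3R)-3-[2,4-dihydroxy-5-(2-methylbut-3-en-2-yl)phenyl]-8-(3-hydroxy-3-methylbutyl)-3,4-dihydro-2H-chromen-7-ol | C=CC(C)(C)c1cc([C@@H]2COc3c(ccc(O)c3CCC(C)(C)O)C2)c(O)cc1O | target

## Step count and least certain steps

Total step count: 18. Longest linear sequence: 15 steps (steps 1 to 11, then 15 to 18). The siloxyalkyne branch has 3 steps (12 to 14) and joins at step 15.

Key step (step 15). The most likely failures are:
- competing light absorption or photoisomerisation by the enone and the silylated aryl ring, which would lower the efficiency of the Wolff rearrangement;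
- dimerisation of the unhindered vinylketene, or its acylation by product phenol, before the siloxyalkyne captures it;
- incomplete thermal conversion of the cyclobutenone.

The fallback generates the same vinylketene without light, by retro-ene fragmentation of a tert-butyl ynol ether. It sets out from aldehyde 15. Takai iodo-olefination (CHI3, CrCl2, THF) should give the (E)-vinyl iodide tert-butyl{[(2R,4E)-2-ArB-5-iodopent-4-en-1-yl]oxy}dimethylsilane F1. Sonogashira coupling of F1 with tert-butoxyethyne (PdCl2(PPh3)2, CuI, i-Pr2NH) should give the enynyl ether tert-butyl{[(2R,4E)-2-ArB-7-tert-butoxyhept-4-en-6-yn-1-yl]oxy}dimethylsilane F2. Heating F2 with 24 in toluene at 80 to 90 °C should expel 2-methylpropene and release vinylketene 25 in the dark, which continues through 26, 27 and 28. The fallback rejoins the route at phenol 29.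

Step 3. The rearrangement may partly go to the carbon between the two oxygens. At the temperature required, the ortho-(1,1-dimethylallyl)phenol may also rearrange further or cyclise onto its own alkene, and silyl transfer between phenols is possible. The fallback replaces the sigmatropic step by a cross-coupling and sets out from 1. Iodination with N-iodosuccinimide should give 4-bromo-6-iodobenzene-1,3-diol F3. Double silylation (TBSCl, imidazole) should give 1-bromo-2,4-bis[tert-butyl(dimethyl)silyloxy]-5-iodobenzene F4. A γ-selective Suzuki–Miyaura coupling of prenylboronic acid pinacol ester at the C–I bond (Pd(OAc)2, bulky biaryl dialkylphosphine, K3PO4) should then install the 1,1-dimethylallyl group and leave the bromide. The fallback rejoins at bromide 7.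

Step 6. Transmetalation of the ortho-silyloxy, electron-rich boronic acid may be slower than its protodeboronation, and the enantioselectivity with so hindered an aryl group is untested. The fallback separates C–C bond formation from stereocontrol and sets out from 10. Suzuki–Miyaura coupling with 4-bromofuran-2(5H)-one (Pd(PPh3)4, anhydrous K3PO4, toluene) should give 4-ArB-furan-2(5H)-one F5. Asymmetric conjugate reduction with a ligated copper hydride (Cu(OAc)2, p-tol-BINAP of the antipode that gives the 4R product, polymethylhydrosiloxane, t-BuOH) should then set C3 without touching the isolated vinyl group. The fallback rejoins at lactone 12.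

Step 1. Alkylation may occur at the hydroxyl next to bromine or at both hydroxyls, because the more acidic phenol is the one that should stay free. The fallback fixes the regiochemistry by introducing bromine after the oxygens are differentiated. It sets out from 2 together with commercial 3-hydroxyphenyl benzoate F6. Bromination of F6 para to the free hydroxyl (N-bromosuccinimide, MeCN) should give 2-bromo-5-hydroxyphenyl benzoate F7. Etherification with 2 (K2CO3, acetone) should give 2-bromo-5-[(3-methylbut-2-en-1-yl)oxy]phenyl benzoate F8. Methanolysis of the benzoate (K2CO3, MeOH) rejoins the route at phenol 3.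

## Further compounds

F1 | step 15 | tert-butyl{[(2R,4E)-2-ArB-5-iodopent-4-en-1-yl]oxy}dimethylsilane | I/C=C/C[C@@H](CO[Si](C)(C)C(C)(C)C)c1cc(C(C)(C)C=C)c(O[Si](C)(C)C(C)(C)C)cc1O[Si](C)(C)C(C)(C)C
F2 | step 15 | tert-butyl{[(2R,4E)-2-ArB-7-tert-butoxyhept-4-en-6-yn-1-yl]oxy}dimethylsilane | CC(C)(C)OC#C/C=C/C[C@@H](CO[Si](C)(C)C(C)(C)C)c1cc(C(C)(C)C=C)c(O[Si](C)(C)C(C)(C)C)cc1O[Si](C)(C)C(C)(C)C
F3 | step 3 | 4-bromo-6-iodobenzene-1,3-diol | Oc1cc(O)c(I)cc1Br
F4 | step 3 | 1-bromo-2,4-bis[tert-butyl(dimethyl)silyloxy]-5-iodobenzene | CC(C)(C)[Si](C)(C)Oc1cc(O[Si](C)(C)C(C)(C)C)c(I)cc1Br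
F5 | step 6 | 4-ArB-furan-2(5H)-one | O=C1C=C(c2cc(C(C)(C)C=C)c(O[Si](C)(C)C(C)(C)C)cc2O[Si](C)(C)C(C)(C)C)CO1
F6 | step 1 | 3-hydroxyphenyl benzoate | O=C(Oc1cccc(O)c1)c1ccccc1
F7 | step 1 | 2-bromo-5-hydroxyphenyl benzoate | O=C(Oc1cc(O)ccc1Br)c1ccccc1
F8 | step 1 | 2-bromo-5-[(3-methylbut-2-en-1-yl)oxy]phenyl benzoate | O=C(Oc1cc(OCC=C(C)C)ccc1Br)c1ccccc1
A1 | alternative 1 | 5-hydroxy-6-[(phenylsulfonyl)methyl]-3,4-dihydro-2H-chromen-2-one | O=C1CCc2c(O)c(CS(=O)(=O)c3ccccc3)ccc2O1
A2 | alternative 1 | 2-ArB-acetaldehyde | O=CCc1cc(C(C)(C)C=C)c(O[Si](C)(C)C(C)(C)C)cc1O[Si](C)(C)C(C)(C)C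
A3 | alternative 1 | (3R)-3-ArB-chroman-2-ol with O7 and the C8 propanoate chain closed as a six-membered lactone (anomeric mixture at C2) | C=CC(C)(C)c1cc([C@@H]2C(O)Oc3c(C2)ccc4OC(=O)CCc34)c(O[Si](C)(C)C(C)(C)C)cc1O[Si](C)(C)C(C)(C)C
A4 | alternative 2 | methyl 2-diazo-2-[4-[tert-butyl(dimethyl)silyloxy]-5-(2-methylbut-3-en-2-yl)-2-({2,4-bis[tert-butyl(dimethyl)silyloxy]-3-[3-methyl-3-(triethylsilyloxy)butyl]phenyl}methoxy)phenyl]acetate | COC(=O)C(=[N+]=[N-])c1cc(C(C)(C)C=C)c(O[Si](C)(C)C(C)(C)C)cc1OCc1ccc(O[Si](C)(C)C(C)(C)C)c(CCC(C)(C)O[Si](CC)(CC)CC)c1O[Si](C)(C)C(C)(C)C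
A5 | alternative 2 | methyl cis-2-{2,4-bis[tert-butyl(dimethyl)silyloxy]-3-[3-methyl-3-(triethylsilyloxy)butyl]phenyl}-6-[tert-butyl(dimethyl)silyloxy]-5-(2-methylbut-3-en-2-yl)-2,3-dihydro-1-benzofuran-3-carboxylate | COC(=O)[C@@H]1[C@H](c2ccc(O[Si](C)(C)C(C)(C)C)c(CCC(C)(C)O[Si](CC)(CC)CC)c2O[Si](C)(C)C(C)(C)C)Oc2cc(O[Si](C)(C)C(C)(C)C)c(C(C)(C)C=C)cc12
A6 | alternative 3 | lithium [2,4-bis(methoxymethoxy)-5-(2-methylbut-3-en-2-yl)phenyl](ethenyl)(pinacolato)borate | [Li+].C=C[B-]1(OC(C)(C)C(C)(C)O1)c1cc(C(C)(C)C=C)c(OCOC)cc1OCOC
A7 | alternative 3 | 1-bromo-2,4-bis[tert-butyl(dimethyl)silyloxy]-3-[3-methyl-3-(triethylsilyloxy)butyl]benzene | Brc1ccc(O[Si](C)(C)C(C)(C)C)c(CCC(C)(C)O[Si](CC)(CC)CC)c1O[Si](C)(C)C(C)(C)C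
A8 | alternative 3 | secondary benzylic pinacol boronate with ring B and boron on C3 and ring A on C4 | CC1(C)OB(OC1(C)C)[C@H](Cc1ccc(O[Si](C)(C)C(C)(C)C)c(CCC(C)(C)O[Si](CC)(CC)CC)c1O[Si](C)(C)C(C)(C)C)c1cc(C(C)(C)C=C)c(OCOC)cc1OCOC
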